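**Plan**
- Numbering: C1 is the carboxyl carbon, the chain runs C1–C16, and the ring is O1 (on C6)–O2 (on C3)–C3–C4–C5–C6. O2 sits on C3, β to C1, so the ring bond O2–C3 and the free CO2H are the two ends of an opened oxetan-2-one spanning C1–C2–C3.
- Retrosynthetic cuts, in order: O2–C3 (peroxide opens the β-lactone); the C6–O1 bond together with the H on the C6 methyl carbon (peroxidation of a C6=CH2 alkene); C2–C3 and C1–O (ketene–aldehyde [2+2]); C5–C6 (Negishi coupling); C8–C9 (conjugate addition).
- Forward: the C6–C16 tail ketone is made first, converted into its terminal enol triflate and joined to the C3–C5 zinc reagent. The ester then becomes the aldehyde, the β-lactone (the only ring before the key step) is built, C6 is oxygenated, and the 1,2-dioxane closes last as the lactone opens.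
- Stereochemistry: C8 comes from the ligand in the copper-catalysed Grignard addition; C4 from methyl (S)-3-hydroxy-2-methylpropanoate; C3 from the cyclocondensation catalyst (R in the lactone), inverted to S in the ring closure. C6 is not controlled, and its epimer is removed by chromatography at the end.

Key step: step 9

Remarks on the chemistry:
- C6 is created without control in step 7. Numbers 15–18 denote the 6R series, carried together with its 6S epimer until the chromatography of step 9.
- For the ligand-controlled steps 1 and 6, the antipode written is the one assumed to give the required sense; the mirror-image ligand is used if a test run shows otherwise.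
- Metal alkoxides, enolates and carboxylates that are only protonated on work-up are treated as the salt form of the product and carry no number.

**Step 1**
Reactants: 1 (8-bromooctyl)benzene; 2 (E)-pent-3-en-2-one
Product: 4 (4R)-4-methyl-12-phenyldodecan-2-one, via (8-phenyloctyl)magnesium bromide 3 (not isolated)
Conditions: Mg, Et2O; then CuBr·SMe2 (5 mol%), (S)-1-[(RP)-2-(diphenylphosphino)ferrocenyl]ethyldicyclohexylphosphine (6 mol%), t-BuOMe, –75 °C, slow addition of 2; aq. NH4Cl
Reagents that add atoms: none
Why: Copper-catalysed enantioselective 1,4-addition of a Grignard reagent to an acyclic (E)-enone, in which the chiral ferrocenyl diphosphine–copper complex differentiates the enone faces and so sets C8 as R, while low temperature and slow enone addition hold back 1,2-addition.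

**Step 2**
Reactants: 4 (4R)-4-methyl-12-phenyldodecan-2-one
Product: 6 (4R)-4-methyl-12-phenyldodec-1-en-2-yl trifluoromethanesulfonate, via lithium enolate 5 (not isolated)
Conditions: LiN(i-Pr)2, THF, –78 °C; PhNTf2, –78 → 0 °C
Reagents that add atoms: N-phenylbis(trifluoromethanesulfonimide), O=S(=O)(N(c1ccccc1)S(=O)(=O)C(F)(F)F)C(F)(F)F
Why: Kinetic deprotonation of the methyl ketone on the CH3 side followed by O-sulfonylation of the terminal enolate (enol triflate formation) should give the 2-triflyloxy-1-alkene, and the C8 centre, being β to the carbonyl group, cannot epimerise.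

**Step 3**
Reactants: 7 methyl (S)-3-hydroxy-2-methylpropanoate
Product: 8 methyl (R)-3-iodo-2-methylpropanoate
Conditions: I2, PPh3, imidazole, CH2Cl2, 0 °C → rt
Reagents that add atoms: iodine, II
Why: Appel-type iodination of the primary alcohol under nearly neutral conditions leaves the α-stereocentre untouched, the change of descriptor from S to R being only a change of substituent priority.

**Step 4**
Reactants: 8 methyl (R)-3-iodo-2-methylpropanoate; 6 (4R)-4-methyl-12-phenyldodec-1-en-2-yl trifluoromethanesulfonate
Product: 10 methyl (2S,6R)-2,6-dimethyl-4-methylidene-14-phenyltetradecanoate, via alkylzinc iodide 9 (not isolated)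
Conditions: Zn dust (BrCH2CH2Br, Me3SiCl activation), DMF, rt; then 6, Pd(PPh3)4 (5 mol%), THF–DMF, 45 °C
Reagents that add atoms: none
Why: Zinc inserts into the primary C–I bond to give an ester-chelated alkylzinc iodide that should undergo Negishi sp3–sp2 cross-coupling with the alkenyl triflate, forming C5–C6 and the 1,1-disubstituted alkene without touching the stereocentres at C4 and C8.

**Step 5**
Reactants: 10 methyl (2S,6R)-2,6-dimethyl-4-methylidene-14-phenyltetradecanoate
Product: 11 (2S,6R)-2,6-dimethyl-4-methylidene-14-phenyltetradecanal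
Conditions: i-Bu2AlH (1.1 equiv), CH2Cl2, –78 °C; MeOH, then aq. potassium sodium tartrate
Reagents that add atoms: none
Why: Partial reduction of the methyl ester with i-Bu2AlH stops at the tetrahedral aluminium hemiacetal at –78 °C, which releases the aldehyde only on work-up, so the epimerisable C4 centre should be preserved if 11 is used at once.

**Step 6**
Reactants: 11 (2S,6R)-2,6-dimethyl-4-methylidene-14-phenyltetradecanal; 12 acetyl bromide
Product: 14 (4R)-4-[(2S,6R)-6-methyl-4-methylidene-14-phenyltetradecan-2-yl]oxetan-2-one, via ketene 13 (not isolated)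
Conditions: AlMe3/(S,S)-BnN[CH2CH(i-Pr)NHSO2CF3]2 (15 mol%), i-Pr2NEt, CH2Cl2, –50 °C
Reagents that add atoms: none
Why: Catalytic asymmetric acyl halide–aldehyde cyclocondensation, in which ketene formed in situ from acetyl bromide and the amine adds in a net [2+2] fashion to the aldehyde bound to the chiral aluminium triamine complex, so that the catalyst and not the substrate dictates the new C3 centre (R, anti to the C4 methyl group).

**Step 7**
Reactants: 14 (4R)-4-[(2S,6R)-6-methyl-4-methylidene-14-phenyltetradecan-2-yl]oxetan-2-one
Product: 15 (4R)-4-[(2S,4R,6R)-4,6-dimethyl-14-phenyl-4-(triethylsilylperoxy)tetradecan-2-yl]oxetan-2-one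
Conditions: Co(thd)2 (thd = 2,2,6,6-tetramethylheptane-3,5-dionate; 10 mol%), O2 (1 atm), Et3SiH (2 equiv), ClCH2CH2Cl, rt
Reagents that add atoms: dioxygen, O=O; triethylsilane, CC[SiH](CC)CC
Why: Isayama–Mukaiyama hydroperoxysilylation, in which a cobalt hydride delivers a hydrogen atom to the CH2 terminus (creating the C6 methyl group), the tertiary C6 radical traps O2 and the peroxy species is silylated under neutral conditions that should spare the β-lactone; nothing in the substrate biases the remote C6 radical, so 15 is expected together with its C6 epimer.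

**Step 8**
Reactants: 15 (4R)-4-[(2S,4R,6R)-4,6-dimethyl-14-phenyl-4-(triethylsilylperoxy)tetradecan-2-yl]oxetan-2-one
Product: 16 (4R)-4-[(2S,4R,6R)-4-hydroperoxy-4,6-dimethyl-14-phenyltetradecan-2-yl]oxetan-2-one
Conditions: 48% aq. HF, MeCN, 0 °C; pH 7 buffer
Reagents that add atoms: none
Why: Fluoride-assisted cleavage of the weak Si–OO bond under acidic, non-nucleophilic conditions (a standard desilylation in the presence of β-lactones) should free the hydroperoxide without generating the peroxy anion prematurely.

**Step 9**
Reactants: 16 (4R)-4-[(2S,4R,6R)-4-hydroperoxy-4,6-dimethyl-14-phenyltetradecan-2-yl]oxetan-2-one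
Product: 18 2-[(3S,4S,6R)-4,6-dimethyl-6-[(2R)-2-methyl-10-phenyldecyl]-1,2-dioxan-3-yl]acetic acid, via potassium peroxide salt 17 (not isolated)
Conditions: KOt-Bu (1.05 equiv), 18-crown-6, THF (0.005 M), –40 → 0 °C; cold 1 M HCl to pH 3; SiO2 chromatography (removal of the C6 epimer)
Reagents that add atoms: none
Why: Proposed new method: tert-butoxide converts the tertiary hydroperoxide fully into its anion 17, whose terminal oxygen attacks C3 anti to the lactone C3–O bond, so that alkyl–oxygen cleavage forms O2–C3 and expels C1 as the carboxylate with release of the four-membered-ring strain. The closest known reaction types are the SN2 alkyl–oxygen opening of 4-alkyl oxetan-2-ones by azide, thiolate and sulfonamide anions, the Lewis-acid-promoted intramolecular opening of β-lactones at the β-carbon by a tethered oxygen with inversion, and the base-mediated cyclisation of hydroperoxides onto secondary sulfonates. The 1,2-dioxane closes in the 6-exo-tet mode through a chair-like array in which the breaking C3–O bond lies outside the new ring and collinear with the incoming oxygen. C3 is set as S by stereospecific inversion of the R lactone carbon (substrate control), while C4, C6 and C8 are spectators. The step needs alkyl–oxygen and not acyl–oxygen attack, which the tether secures because intramolecular acyl attack would have to pass through an eight-membered cyclic perester whereas C3 is reached in a six-membered array, and high dilution keeps intermolecular acyl attack slow. Elimination to the enoate is disfavoured because the enolate π system of the lactone is orthogonal to the C3–O bond, and the single equivalent of base is consumed as the carboxylate forms, which protects the C3–H of the product peroxide from base-induced fragmentation.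

**Compound list**
1 | (8-bromooctyl)benzene | BrCCCCCCCCc1ccccc1 | starting material
2 | (E)-pent-3-en-2-one | C/C=C/C(C)=O | starting material
3 | (8-phenyloctyl)magnesium bromide | Br[Mg]CCCCCCCCc1ccccc1 | intermediate (not isolated)
4 | (4R)-4-methyl-12-phenyldodecan-2-one | C[C@H](CCCCCCCCc1ccccc1)CC(C)=O | intermediate
5 | lithium (4R)-4-methyl-12-phenyldodec-1-en-2-olate | C[C@H](CCCCCCCCc1ccccc1)CC(=C)[O-].[Li+] | intermediate (not isolated)
6 | (4R)-4-methyl-12-phenyldodec-1-en-2-yl trifluoromethanesulfonate | C[C@H](CCCCCCCCc1ccccc1)CC(=C)OS(=O)(=O)C(F)(F)F | intermediate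
7 | methyl (S)-3-hydroxy-2-methylpropanoate | C[C@@H](CO)C(=O)OC | starting material
8 | methyl (R)-3-iodo-2-methylpropanoate | C[C@@H](CI)C(=O)OC | intermediate
9 | iodo[(2R)-3-methoxy-2-methyl-3-oxopropyl]zinc | C[C@@H](C[Zn]I)C(=O)OC | intermediate (not isolated)
10 | methyl (2S,6R)-2,6-dimethyl-4-methylidene-14-phenyltetradecanoate | C[C@H](CCCCCCCCc1ccccc1)CC(=C)C[C@H](C)C(=O)OC | intermediate
11 | (2S,6R)-2,6-dimethyl-4-methylidene-14-phenyltetradecanal | C[C@H](CCCCCCCCc1ccccc1)CC(=C)C[C@H](C)C=O | intermediate
12 | acetyl bromide | CC(=O)Br | starting material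
13 | ketene | C=C=O | intermediate (not isolated)
14 | (4R)-4-[(2S,6R)-6-methyl-4-methylidene-14-phenyltetradecan-2-yl]oxetan-2-one | C[C@H](CCCCCCCCc1ccccc1)CC(=C)C[C@H](C)[C@H]1CC(=O)O1 | intermediate
15 | (4R)-4-[(2S,4R,6R)-4,6-dimethyl-14-phenyl-4-(triethylsilylperoxy)tetradecan-2-yl]oxetan-2-one | C[C@H](CCCCCCCCc1ccccc1)C[C@@](C)(OO[Si](CC)(CC)CC)C[C@H](C)[C@H]1CC(=O)O1 | intermediate
16 | (4R)-4-[(2S,4R,6R)-4-hydroperoxy-4,6-dimethyl-14-phenyltetradecan-2-yl]oxetan-2-one | C[C@H](CCCCCCCCc1ccccc1)C[C@@](C)(OO)C[C@H](C)[C@H]1CC(=O)O1 | intermediate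
17 | potassium salt of 16 (peroxy anion on C6) | C[C@H](CCCCCCCCc1ccccc1)C[C@@](C)(O[O-])C[C@H](C)[C@H]1CC(=O)O1.[K+] | intermediate (not isolated)
18 | 2-[(3S,4S,6R)-4,6-dimethyl-6-[(2R)-2-methyl-10-phenyldecyl]-1,2-dioxan-3-yl]acetic acid | C[C@H](CCCCCCCCc1ccccc1)C[C@]1(C)C[C@H](C)[C@H](CC(=O)O)OO1 | target

**Step count**
Total: 9 steps. Longest linear sequence: 8 steps (steps 1, 2, 4, 5, 6, 7, 8, 9 from (8-bromooctyl)benzene); step 3 is the side branch.

**Steps most likely to fail**

1. Step 9. The peroxy anion may be too slow at the β-branched C3, so that intermolecular acyl attack (oligomeric peresters), acyl opening by adventitious hydroxide or base-induced fragmentation of the product take over.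
 Fallback with established chemistry, from 14 back to 18:
 - LiBH4 (THF, 0 °C) would reduce the lactone of 14 to the 1,3-diol F1.
 - TBSCl/imidazole would give the primary silyl ether F2, and MsCl/Et3N the secondary C3 mesylate F3.
 - Peroxidation as in step 7 would give the silyl peroxide F4, and aqueous HF in MeCN would remove both silyl groups to give the hydroperoxy alcohol F5.
 - KOt-Bu/18-crown-6 (one equivalent, THF) would close the ring by the known 6-exo-tet displacement of the sulfonate with inversion at C3, giving the dioxane ethanol F6.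
 - Oxidation of the primary alcohol with TEMPO/PhI(OAc)2 in aqueous MeCN would rejoin the route at 18.
 - Keeping C1 at the alcohol level during the displacement avoids the loss of the sulfonate by elimination that a C1 ester would suffer.

2. Step 6. The required anti relationship between the lactone oxygen and the C4 methyl group runs against the Felkin preference of the α-methyl aldehyde, so catalyst and substrate control are mismatched. Turnover with an α-branched aldehyde may also be slow, and the amine base may epimerise C4.
 Fallback, from 11 back to 14: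
 - A tin-mediated acetate aldol with (S)-3-acetyl-4-isopropyl-1,3-thiazolidine-2-thione (Sn(OTf)2, N-ethylpiperidine, CH2Cl2, –78 °C), in which the auxiliary overrides the aldehyde bias, should give the (3R)-β-hydroxy acyl thiazolidinethione F7.
 - LiOH in aqueous THF would release the β-hydroxy acid F8.
 - Carboxyl activation with PhSO2Cl in pyridine (0 °C), a lactonisation that retains the C3 configuration, would return to the route at 14.

3. Step 7. The peroxy intermediate may be over-reduced to the tertiary alcohol, the lactone may be opened by silanol or cobalt alkoxide by-products, or conversion may stall.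
 Fallback, from 14 back to 16:
 - A cobalt-catalysed hydrogen-atom-transfer hydrochlorination (Co(BF4)2·6H2O with the Schiff base of 3,5-di-tert-butylsalicylaldehyde and potassium 2,2-diphenylglycinate, PhSiH3, TsCl, EtOH) would give the tertiary chloride F9.
 - Silver-assisted perhydrolysis (AgOTf, anhydrous H2O2 in Et2O, 0 °C), an ionic substitution at the tertiary carbon, would deliver the hydroperoxide and rejoin the route at 16, bypassing 15 and step 8.
 - C6 would again arise as both epimers.

**Further compounds**
F1 | step 9 | (3R,4S,8R)-4,8-dimethyl-6-methylidene-16-phenylhexadecane-1,3-diol | C[C@H](CCCCCCCCc1ccccc1)CC(=C)C[C@H](C)[C@H](O)CCO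
F2 | step 9 | (3R,4S,8R)-1-[(tert-butyldimethylsilyl)oxy]-4,8-dimethyl-6-methylidene-16-phenylhexadecan-3-ol | C[C@H](CCCCCCCCc1ccccc1)CC(=C)C[C@H](C)[C@H](O)CCO[Si](C)(C)C(C)(C)C
F3 | step 9 | (3R,4S,8R)-1-[(tert-butyldimethylsilyl)oxy]-4,8-dimethyl-6-methylidene-16-phenylhexadecan-3-yl methanesulfonate | C[C@H](CCCCCCCCc1ccccc1)CC(=C)C[C@H](C)[C@H](OS(C)(=O)=O)CCO[Si](C)(C)C(C)(C)C
F4 | step 9 | (3R,4S,6R,8R)-1-[(tert-butyldimethylsilyl)oxy]-4,6,8-trimethyl-16-phenyl-6-[(triethylsilyl)peroxy]hexadecan-3-yl methanesulfonate | C[C@H](CCCCCCCCc1ccccc1)C[C@@](C)(OO[Si](CC)(CC)CC)C[C@H](C)[C@H](OS(C)(=O)=O)CCO[Si](C)(C)C(C)(C)C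
F5 | step 9 | (3R,4S,6R,8R)-6-hydroperoxy-1-hydroxy-4,6,8-trimethyl-16-phenylhexadecan-3-yl methanesulfonate | C[C@H](CCCCCCCCc1ccccc1)C[C@@](C)(OO)C[C@H](C)[C@H](OS(C)(=O)=O)CCO
F6 | step 9 | 2-[(3S,4S,6R)-4,6-dimethyl-6-[(2R)-2-methyl-10-phenyldecyl]-1,2-dioxan-3-yl]ethan-1-ol | C[C@H](CCCCCCCCc1ccccc1)C[C@]1(C)C[C@H](C)[C@H](CCO)OO1
F7 | step 6 | (3R,4S,8R)-3-hydroxy-4,8-dimethyl-6-methylidene-16-phenyl-1-[(4S)-4-(propan-2-yl)-2-sulfanylidene-1,3-thiazolidin-3-yl]hexadecan-1-one | C[C@H](CCCCCCCCc1ccccc1)CC(=C)C[C@H](C)[C@H](O)CC(=O)N1[C@@H](C(C)C)CSC1=S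
F8 | step 6 | (3R,4S,8R)-3-hydroxy-4,8-dimethyl-6-methylidene-16-phenylhexadecanoic acid | C[C@H](CCCCCCCCc1ccccc1)CC(=C)C[C@H](C)[C@H](O)CC(=O)O
F9 | step 7 | (4R)-4-[(2S,6R)-4-chloro-4,6-dimethyl-14-phenyltetradecan-2-yl]oxetan-2-one (both epimers at the chlorinated carbon) | C[C@H](CCCCCCCCc1ccccc1)CC(C)(Cl)C[C@H](C)[C@H]1CC(=O)O1
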